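**Strategy.** The furofuran is traced back to its 4,8-dione, whose two lactone C–O bonds (O3–C4 in ring A, C1–C2–O3–C4–C5, and O7–C8 in ring B, C5–C6–O7–C8–C1) are cut to give an open diethyl 2,3-diaroylsuccinate. In that precursor the ring-fusion carbons C1 and C5 each sit between an aryl ketone (C2, C6) and an ester (C8, C4), so they epimerise freely. One operation, a double asymmetric transfer hydrogenation with dynamic kinetic resolution followed by double lactonisation, is meant to reduce both ketones with the same facial sense, fix C1 and C5, and close both rings of the cis-fused exo,exo-dilactone. Reduction, double etherification and debenzylation finish the route.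

Key step: step 5

Numbering: atom labels C1–C8 follow the 3,7-dioxabicyclo[3.3.0]octane numbering of the target (C1/C5 ring fusion, C2/C6 aryl-bearing, O3/O7, C4/C8) and are used for the corresponding atoms of open-chain compounds.

Assumption: the (S,S)-TsDPEN complex is taken to give S carbinols from these aryl ketones, as it does with simple aryl alkyl ketones; if the sense proves opposite, the (R,R) complex is used with no other change.

Step 1
Reactants: 1 3-hydroxy-4,5-dimethoxybenzoic acid
Product: 3 3-(benzyloxy)-4,5-dimethoxybenzoic acid, via benzyl ester 2 (not isolated)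
Conditions: BnBr (2.2 equiv), K2CO3, DMF, 60 °C; then NaOH, MeOH/H2O, 60 °C; HCl work-up
Reagents that add atoms: benzyl bromide, BrCc1ccccc1
Why: Williamson etherification of the phenoxide (the carboxylate is benzylated as well) followed by saponification of the benzyl ester in the same flask should leave only the base-stable aryl benzyl ether.

Step 2
Reactants: 3 3-(benzyloxy)-4,5-dimethoxybenzoic acid, 4 potassium ethyl malonate
Product: 6 ethyl 3-[3-(benzyloxy)-4,5-dimethoxyphenyl]-3-oxopropanoate, via acyl imidazole 5 (not isolated)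
Conditions: CDI, THF, rt; then 4, MgCl2, Et3N, MeCN, rt → 50 °C; aq HCl
Reagents that add atoms: none
Why: Masamune–Brooks homologation, in which the acyl imidazole C-acylates the magnesium enolate of the malonate half-ester and the acylmalonate decarboxylates on acidification to the β-keto ester.

Step 3
Reactants: 6 ethyl 3-[3-(benzyloxy)-4,5-dimethoxyphenyl]-3-oxopropanoate
Product: 7 ethyl 3-[3-(benzyloxy)-4,5-dimethoxyphenyl]-2-chloro-3-oxopropanoate (racemic)
Conditions: NCS (1.0 equiv), Mg(ClO4)2 (10 mol %), EtOAc, rt
Reagents that add atoms: N-chlorosuccinimide, O=C1CCC(=O)N1Cl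
Why: electrophilic α-chlorination of the magnesium-chelated enol of a 1,3-dicarbonyl compound, held at the monochloride by one equivalent of NCS; the chloride is chosen because it transfers halogen to enolates far less readily than a bromide would in step 4.

Step 4
Reactants: 8 ethyl 3-oxo-3-(3,4,5-trimethoxyphenyl)propanoate, 7 ethyl 3-[3-(benzyloxy)-4,5-dimethoxyphenyl]-2-chloro-3-oxopropanoate
Product: 9 diethyl 2-[3-(benzyloxy)-4,5-dimethoxybenzoyl]-3-(3,4,5-trimethoxybenzoyl)butanedioate (stereoisomers interconvert; none specified)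
Conditions: NaH (1.0 equiv), THF, 0 °C; then 7, THF/DMF, 0 °C → rt
Reagents that add atoms: none
Why: SN2 C-alkylation of the sodium enolate of a β-keto ester by a chloride activated by two carbonyl groups, the classical entry to 2,3-diacylsuccinates, forms the C1–C5 bond; its stereochemistry is irrelevant because C1 and C5 epimerise in step 5.

Step 5
Reactants: 9 diethyl 2-[3-(benzyloxy)-4,5-dimethoxybenzoyl]-3-(3,4,5-trimethoxybenzoyl)butanedioate
Product: 12 (1S,2S,5S,6S)-2-[3-(benzyloxy)-4,5-dimethoxyphenyl]-6-(3,4,5-trimethoxyphenyl)-3,7-dioxabicyclo[3.3.0]octane-4,8-dione (exo,exo), via diol diester 10 (not isolated), via hydroxy ester monolactone 11 (not isolated)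
Conditions: RuCl[(S,S)-TsDPEN](p-cymene) (5 mol %), HCO2H/Et3N (1:1), DMF, 25 °C; aqueous wash; then CSA (10 mol %), CH2Cl2, rt
Reagents that add atoms: none
Why: Proposed new method: in the triethylammonium formate buffer C1 and C5 of 9, each a 1,3-dicarbonyl C–H between an aryl ketone and an ester, epimerise through their enols while the Ru–H/N–H form of the catalyst passes hydride and proton to the ketone carbons C2 and C6 in an outer-sphere six-membered transition state, and the two carbinols then acylate onto the γ-esters under mild acid. The closest known reaction type is Ru–TsDPEN transfer hydrogenation with dynamic kinetic resolution of α-substituted β-keto esters followed by lactonisation, known for one ketone and one ring but not for two on one succinate. Ring A (C1–C2–O3–C4–C5) closes 5-exo-trig by attack of the C2 hydroxyl on the C4 ester and ring B (C5–C6–O7–C8–C1) closes 5-exo-trig by attack of the C6 hydroxyl on the C8 ester, each with loss of ethanol. C2 and C6 are set by the catalyst, which places each aryl group next to its η6-arene and should therefore give the S carbinol at both ketones, the two aryl groups differing only in one remote meta ether. C1 and C5 are set in the same hydride transfers by Felkin-type selection among the equilibrating epimers: the bulky catalyst should attack anti to the large succinate arm with the α-hydrogen beside the aryl ring, which gives the like (S carbinol, S α-carbon) pair that puts each aryl trans to the neighbouring carboxyl carbon and hence exo after closure. The step needs the same facial sense at both ketones and the same relative sense at both α-carbons; the near-twofold symmetry of 9 secures both, running the reduction cold and lactonising only afterwards keeps both ketones reducing as open-chain keto esters, and the cis ring fusion filters the outcome because only a diol with like-configured C1 and C5 can close both lactones, so mismatched material remains a more polar hydroxy ester.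

Step 6
Reactants: 12 (1S,2S,5S,6S)-2-[3-(benzyloxy)-4,5-dimethoxyphenyl]-6-(3,4,5-trimethoxyphenyl)-3,7-dioxabicyclo[3.3.0]octane-4,8-dione
Product: 13 (1S,2R,3R,4S)-1-[3-(benzyloxy)-4,5-dimethoxyphenyl]-2,3-bis(hydroxymethyl)-4-(3,4,5-trimethoxyphenyl)butane-1,4-diol
Conditions: LiAlH4, THF, 0 °C → rt; aq potassium sodium tartrate work-up
Reagents that add atoms: none
Why: hydride reduction of both γ-lactones to 1,4-diols breaks only the acyl C–O bonds, so the benzylic C–O bonds at C2 and C6 and the configurations at C1 and C5 should be carried through unchanged.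

Step 7
Reactants: 13 (1S,2R,3R,4S)-1-[3-(benzyloxy)-4,5-dimethoxyphenyl]-2,3-bis(hydroxymethyl)-4-(3,4,5-trimethoxyphenyl)butane-1,4-diol
Product: 15 (1R,2S,5R,6S)-2-[3-(benzyloxy)-4,5-dimethoxyphenyl]-6-(3,4,5-trimethoxyphenyl)-3,7-dioxabicyclo[3.3.0]octane (exo,exo), via primary bis(mesylate) 14 (not isolated)
Conditions: MsCl (2.2 equiv), pyridine, 0 → 40 °C
Reagents that add atoms: none
Why: the two primary hydroxyls are sulfonylated faster than the hindered benzylic ones, and double 5-exo-tet Williamson closure (O3 onto C4, O7 onto C8) then breaks only primary C–O bonds, an established way from such tetrols to furofurans that retains all four stereocentres.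

Step 8
Reactants: 15 (1R,2S,5R,6S)-2-[3-(benzyloxy)-4,5-dimethoxyphenyl]-6-(3,4,5-trimethoxyphenyl)-3,7-dioxabicyclo[3.3.0]octane
Product: 16 (1R,2S,5R,6S)-2-(3-hydroxy-4,5-dimethoxyphenyl)-6-(3,4,5-trimethoxyphenyl)-3,7-dioxabicyclo[3.3.0]octane (target)
Conditions: H2 (1 atm), 10% Pd/C, EtOAc, rt, stopped after one equivalent of H2
Reagents that add atoms: none
Why: hydrogenolysis of an aryl benzyl ether under neutral conditions at atmospheric pressure is much faster than cleavage of the cyclic benzylic ethers C2–O3 and C6–O7, so the core should survive.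

**Compound list**

1 | 3-hydroxy-4,5-dimethoxybenzoic acid | COc1cc(C(=O)O)cc(O)c1OC | starting material
2 | benzyl 3-(benzyloxy)-4,5-dimethoxybenzoate (not isolated) | COc1cc(C(=O)OCc2ccccc2)cc(OCc3ccccc3)c1OC | intermediate
3 | 3-(benzyloxy)-4,5-dimethoxybenzoic acid | COc1cc(C(=O)O)cc(OCc2ccccc2)c1OC | intermediate
4 | potassium ethyl malonate | CCOC(=O)CC(=O)[O-].[K+] | starting material
5 | 1-[3-(benzyloxy)-4,5-dimethoxybenzoyl]-1H-imidazole (not isolated) | COc1cc(C(=O)n2ccnc2)cc(OCc3ccccc3)c1OC | intermediate
6 | ethyl 3-[3-(benzyloxy)-4,5-dimethoxyphenyl]-3-oxopropanoate | CCOC(=O)CC(=O)c1cc(OC)c(OC)c(OCc2ccccc2)c1 | intermediate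
7 | ethyl 3-[3-(benzyloxy)-4,5-dimethoxyphenyl]-2-chloro-3-oxopropanoate (racemic) | CCOC(=O)C(Cl)C(=O)c1cc(OC)c(OC)c(OCc2ccccc2)c1 | intermediate
8 | ethyl 3-oxo-3-(3,4,5-trimethoxyphenyl)propanoate | CCOC(=O)CC(=O)c1cc(OC)c(OC)c(OC)c1 | starting material
9 | diethyl 2-[3-(benzyloxy)-4,5-dimethoxybenzoyl]-3-(3,4,5-trimethoxybenzoyl)butanedioate (interconverting stereoisomers) | CCOC(=O)C(C(=O)c1cc(OCc2ccccc2)c(OC)c(OC)c1)C(C(=O)c1cc(OC)c(OC)c(OC)c1)C(=O)OCC | intermediate
10 | diethyl (2S,3S)-2-{(S)-[3-(benzyloxy)-4,5-dimethoxyphenyl](hydroxy)methyl}-3-[(S)-hydroxy(3,4,5-trimethoxyphenyl)methyl]butanedioate (not isolated) | COc1cc(cc(OCc2ccccc2)c1OC)[C@@H](O)[C@@H](C(=O)OCC)[C@H](C(=O)OCC)[C@H](O)c3cc(OC)c(OC)c(OC)c3 | intermediate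
11 | ethyl (2S,3S,4S)-2-[3-(benzyloxy)-4,5-dimethoxyphenyl]-4-[(S)-hydroxy(3,4,5-trimethoxyphenyl)methyl]-5-oxooxolane-3-carboxylate (not isolated) | COc1cc(cc(OCc4ccccc4)c1OC)[C@H]2OC(=O)[C@H]([C@H](O)c3cc(OC)c(OC)c(OC)c3)[C@@H]2C(=O)OCC | intermediate
12 | (1S,2S,5S,6S)-2-[3-(benzyloxy)-4,5-dimethoxyphenyl]-6-(3,4,5-trimethoxyphenyl)-3,7-dioxabicyclo[3.3.0]octane-4,8-dione (exo,exo) | COc1cc(cc(OCc4ccccc4)c1OC)[C@H]2OC(=O)[C@H]3[C@@H]2C(=O)O[C@@H]3c5cc(OC)c(OC)c(OC)c5 | intermediate
13 | (1S,2R,3R,4S)-1-[3-(benzyloxy)-4,5-dimethoxyphenyl]-2,3-bis(hydroxymethyl)-4-(3,4,5-trimethoxyphenyl)butane-1,4-diol | COc1cc(cc(OCc2ccccc2)c1OC)[C@@H](O)[C@@H](CO)[C@H](CO)[C@H](O)c3cc(OC)c(OC)c(OC)c3 | intermediate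
14 | (2R,3R)-2-{(S)-[3-(benzyloxy)-4,5-dimethoxyphenyl](hydroxy)methyl}-3-[(S)-hydroxy(3,4,5-trimethoxyphenyl)methyl]butane-1,4-diyl dimethanesulfonate (not isolated) | COc1cc(cc(OCc2ccccc2)c1OC)[C@@H](O)[C@@H](COS(C)(=O)=O)[C@H](COS(C)(=O)=O)[C@H](O)c3cc(OC)c(OC)c(OC)c3 | intermediate
15 | (1R,2S,5R,6S)-2-[3-(benzyloxy)-4,5-dimethoxyphenyl]-6-(3,4,5-trimethoxyphenyl)-3,7-dioxabicyclo[3.3.0]octane (exo,exo) | COc1cc(cc(OCc4ccccc4)c1OC)[C@H]2OC[C@H]3[C@@H]2CO[C@@H]3c5cc(OC)c(OC)c(OC)c5 | intermediate
16 | (1R,2S,5R,6S)-2-(3-hydroxy-4,5-dimethoxyphenyl)-6-(3,4,5-trimethoxyphenyl)-3,7-dioxabicyclo[3.3.0]octane (CNP0181235.1) | COc1cc([C@H]2OC[C@H]3[C@@H]2CO[C@@H]3c2cc(OC)c(OC)c(OC)c2)cc(O)c1OC | target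

Total step count: 8
Longest linear sequence: 8 steps (1 → 3 → 6 → 7 → 9 → 12 → 13 → 15 → 16)

**Steps most likely to fail**

1. Step 5. What may go wrong:
- the hydride transfer may discriminate poorly between the C1 and C5 epimers;
- the first lactone may close before the second ketone is reduced, after which ring A would bias C5 toward the arrangement that cannot form ring B;
- the 1,4-diketone may cyclodehydrate to a furan under the acidic buffer;
- the substrate may fragment by retro-aldol or retro-Claisen cleavage.

Fallback (known chemistry, from 9 back to 12): the chiral catalyst is given up in favour of chelation control and resolution. Reduction of 9 with Zn(BH4)2 (Et2O, 0 °C), the established way to the syn relationship in α-substituted β-keto esters, would convert the portion of 9 with like-configured C1 and C5 into racemic diol diester, that is 10 together with the mirror-image diol diester F1. Acid-catalysed lactonisation (CSA, CH2Cl2) would give the racemic exo,exo-dilactone, 12 together with the mirror-image dilactone F2, purified by crystallisation. Preparative chromatography on a chiral stationary phase would remove F2 and return the route at 12, at the cost of more than half of the material.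

2. Step 4. What may go wrong:
- chlorine may be transferred from 7 to the enolate of 8, which would scramble the two halves into symmetrical diaroylsuccinates;
- proton transfer from the more acidic 7 may quench the nucleophile;
- O-alkylation or Feist–Benary-type closure may lead to furans.

Fallback (from 8 back to 9): the C1–C5 alkylation is replaced by a C5–C6 acylation with no halogenated keto ester. Alkylation of the sodium enolate of 8 with ethyl bromoacetate (NaH, THF) should give diethyl 2-(3,4,5-trimethoxybenzoyl)butanedioate F3. Double deprotonation (NaH, then LiN(iPr)2, THF, −78 °C) would form the dianion, whose ester-enolate carbon is C-acylated by acyl imidazole 5 (made from 3 and CDI as in step 2), rejoining the route at 9.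

3. Step 7. What may go wrong:
- the benzylic hydroxyls may be sulfonylated too, with ionisation or chloride substitution at C2/C6;
- one primary oxygen may displace the other primary sulfonate, closing a 3,4-disubstituted oxolane in place of the bicycle.

Fallback (from 12 back to 15, bypassing 13 and 14): partial reduction of 12 with iBu2AlH (CH2Cl2, −78 °C) should give the bis-lactol F4. Ionic deoxygenation with Et3SiH/BF3·OEt2 (CH2Cl2, −78 → −20 °C) through the two cyclic oxocarbenium ions would then give 15 directly; since exo,exo is the thermodynamically preferred arrangement, any reversible benzylic ionisation should not erode it.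

**Further compounds**

F1 | step 5 | mirror-image diol diester, diethyl (2R,3R)-2-{(R)-[3-(benzyloxy)-4,5-dimethoxyphenyl](hydroxy)methyl}-3-[(R)-hydroxy(3,4,5-trimethoxyphenyl)methyl]butanedioate | COc1cc(cc(OCc2ccccc2)c1OC)[C@H](O)[C@H](C(=O)OCC)[C@@H](C(=O)OCC)[C@@H](O)c3cc(OC)c(OC)c(OC)c3
F2 | step 5 | mirror-image dilactone, (1R,2R,5R,6R)-2-[3-(benzyloxy)-4,5-dimethoxyphenyl]-6-(3,4,5-trimethoxyphenyl)-3,7-dioxabicyclo[3.3.0]octane-4,8-dione | COc1cc(cc(OCc4ccccc4)c1OC)[C@@H]2OC(=O)[C@@H]3[C@H]2C(=O)O[C@H]3c5cc(OC)c(OC)c(OC)c5
F3 | step 4 | diethyl 2-(3,4,5-trimethoxybenzoyl)butanedioate (racemic) | CCOC(=O)CC(C(=O)OCC)C(=O)c1cc(OC)c(OC)c(OC)c1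
F4 | step 7 | bis-lactol, (1S,2S,5S,6S)-2-[3-(benzyloxy)-4,5-dimethoxyphenyl]-6-(3,4,5-trimethoxyphenyl)-3,7-dioxabicyclo[3.3.0]octane-4,8-diol (mixture of anomers) | COc1cc(cc(OCc4ccccc4)c1OC)[C@H]2OC(O)[C@H]3[C@@H]2C(O)O[C@@H]3c5cc(OC)c(OC)c(OC)c5
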